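Everything rests on cutting both ring bonds of spiro carbon C6, C5–C6 and C1–C6 (cyclohexane ring: C1 bears ethyl, C2 and C4 methyl, C3 and C5 Ar = 2,4,5-trimethoxyphenyl). The feature exploited: C1 and C5 both lie β to C3, so a C3 carbonyl makes them the two acceptor carbons of a divinyl ketone, while C6 is the carbon para to OH of 2,5-dimethoxyphenol. One flask bonds this carbon to C5 (chiral acid), then to C1 (base), closing the cyclohexanone ring, turning the arene into the cyclohexadienone ring and setting five stereocentres. The precursor is that divinyl ketone with C1=C2 stored as a β-acetoxy ketone, so C5 reacts first and Nazarov closure is excluded.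

Key step: step 4

Numbering: the ring locants C1–C6 are also used for open-chain intermediates. Systematic names carry their own locants.

Design remark: in the free divinyl ketone the alkyl-substituted C1 is the more electrophilic terminus, and acid can trigger a 4π closure. The dearomatising step would then be left with the donor-deactivated C5 acceptor. Masking C1=C2 as the aldol acetate keeps the carbon skeleton and both bond formations, fixes the order C5 then C1, and costs no extra step.

Assumption: the (R) catalyst is taken to deliver the C5 configuration drawn. If the sense is opposite, the (S) catalyst is used.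

Step 1
Reactants: 1 3-pentanone; 2 2,4,5-trimethoxybenzaldehyde
Product: 3 (E)-2-methyl-1-(2,4,5-trimethoxyphenyl)pent-1-en-3-one
Conditions: 1 (5 equiv), KOH (0.3 equiv), MeOH–H2O, 60 °C
Reagents that add atoms: none
Why: Claisen–Schmidt condensation in which the aldehyde cannot enolise, excess ketone suppresses a second condensation, and E1cB loss of water gives the E enone because aryl and acyl avoid each other.

Step 2
Reactants: 3 (E)-2-methyl-1-(2,4,5-trimethoxyphenyl)pent-1-en-3-one; 4 propanal
Product: 5 (E)-5-hydroxy-2,4-dimethyl-1-(2,4,5-trimethoxyphenyl)hept-1-en-3-one (racemic; 4,5-syn expected to prevail)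
Conditions: LiN(i-Pr)2 (1.05 equiv), THF, −78 °C; 4 (1.2 equiv), −78 °C; H2O–THF quench
Reagents that add atoms: none
Why: Directed lithium aldol addition in which only the ethyl CH2 of 3 can be deprotonated, the preformed enolate takes up propanal before it can self-condense, and the two new stereocentres need no control because step 4 erases them.

Step 3
Reactants: 5 (E)-5-hydroxy-2,4-dimethyl-1-(2,4,5-trimethoxyphenyl)hept-1-en-3-one
Product: 6 (E)-4,6-dimethyl-5-oxo-7-(2,4,5-trimethoxyphenyl)hept-6-en-3-yl acetate (latent form, same carbon skeleton, of (1E,4E)-2,4-dimethyl-1-Ar-hepta-1,4-dien-3-one)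
Conditions: Ac2O (1.5 equiv), 4-(dimethylamino)pyridine (5 mol %), pyridine, CH2Cl2, 0 °C
Reagents that add atoms: acetic anhydride CC(=O)OC(C)=O
Why: Nucleophile-catalysed O-acetylation of a secondary alcohol under conditions too mild for E1cB elimination stores the C1=C2 bond as an isolable β-acetoxy ketone.

Step 4
Reactants: 6 (E)-4,6-dimethyl-5-oxo-7-(2,4,5-trimethoxyphenyl)hept-6-en-3-yl acetate; 7 2,5-dimethoxyphenol
Product: 10 (6S,7R,8S,10S,11R)-7-ethyl-1,4-dimethoxy-8,10-dimethyl-11-(2,4,5-trimethoxyphenyl)spiro[5.5]undeca-1,4-diene-3,9-dione, via C5 adduct acetate 8 (not isolated), via phenol enone 9 (not isolated)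
Conditions: (i) 7 (1.2 equiv), (R)-3,3'-bis(2,4,6-triisopropylphenyl)-1,1'-binaphthyl-2,2'-diyl N-(trifluoromethanesulfonyl)phosphoramide (10 mol %), 4 Å MS, toluene (1 M), −20 °C; (ii) same flask, THF, KOt-Bu (1.3 equiv), −40 → 0 °C; AcOH, −40 °C
Reagents that add atoms: none
Why: Proposed new method: the chiral acid protonates the only enone of 6 while its phosphoryl oxygen holds the phenol O–H, and the ring carbon para to OH adds to benzylic C5 in a Friedel–Crafts conjugate addition to give 8, with no second enone present that could divert the attack to C1 or allow a Nazarov 4π closure. Phenolate base then expels acetate by E1cB to unveil the E enone of 9, and the same carbon, now the para position of a phenolate, adds to C1 in a 6-endo-trig Michael closure that forms the cyclohexanone ring and converts the arene into the cyclohexadienone ring. The closest known reaction types are [5+1] double Michael spiroannulations of divinyl ketones with 1,3-dicarbonyl pronucleophiles, acid-catalysed conjugate additions of phenols to enones and alkylative para-dearomatisation of phenolates, but one phenol carbon serving twice with a Michael-type loss of aromaticity has not been shown. C5 is set by the chiral ion pair, and C4, first set by protonation of the enol and still epimerisable under the base, enters the ring as the equatorial methyl trans to the C5 aryl. In the chair-like closure the C5 aryl is equatorial, the E geometry places ethyl equatorial and thus cis to that aryl (C1), the bare CH edge of the phenolate takes the axial site because the methoxy-bearing edge would clash with the axial groups on C2 and C4 (C6), and a phenol O–H protonates the enolate at C2 from the face away from ethyl and from the axial CH edge, leaving methyl cis to ethyl. The step needs para attack (the ortho carbon is wedged between OH and OMe and O-adducts revert), closure that is not undone by rearomatising retro-Michael cleavage (vinylogous-ester stabilisation of the dienone, a six-membered tether and only catalytic residual base work for it) and no re-enolisation at C2 (phenolate is a far weaker base than the ketone enolate and the flask is quenched cold with AcOH).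

Step 5
Reactants: 10 spiro ketone (name as in step 4); 11 1-bromo-2,4,5-trimethoxybenzene
Product: 14 (6S,7R,8S,9S,10S,11R)-7-ethyl-9-hydroxy-1,4-dimethoxy-8,10-dimethyl-9,11-bis(2,4,5-trimethoxyphenyl)spiro[5.5]undeca-1,4-dien-3-one, via aryllithium 12 (not isolated), via arylcerium dichloride 13 (not isolated)
Conditions: 11 (1.4 equiv), n-BuLi (1.4 equiv), THF, −78 °C; anhydrous CeCl3 (1.5 equiv), −78 °C; 10, −78 °C; H2O–THF quench
Reagents that add atoms: none
Why: Imamoto organocerium 1,2-addition in which the weakly basic, oxophilic aryl cerium reagent adds to the hindered enolisable C3 ketone without forming the enolate that could open the ring, the cross-conjugated vinylogous-ester carbonyl of the cyclohexadienone ring is the poorer electrophile, and aryl is expected to enter anti to the axial C2 methyl, although the C3 configuration is erased in step 6.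

Step 6
Reactants: 14 tertiary benzylic alcohol (name as in step 5)
Product: 15 tatanan B, (6S,7R,8S,9S,10R,11R)-7-ethyl-1,4-dimethoxy-8,10-dimethyl-9,11-bis(2,4,5-trimethoxyphenyl)spiro[5.5]undeca-1,4-dien-3-one
Conditions: Et3SiH (10 equiv), CF3CO2H (5 equiv), CH2Cl2, −40 → −10 °C; aq NaHCO3
Reagents that add atoms: none
Why: Ionic (Kursanov–Parnes) deoxygenation in which the alcohol ionises at low temperature to a 2,4,5-trimethoxybenzylic cation and excess Et3SiH delivers hydride along the axial trajectory, on the face opposite the axial C2 methyl and the axial CH edge of the cyclohexadienone ring, so that the aryl group ends equatorial and C3 is set.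

Compound list
1 | 3-pentanone | CCC(=O)CC | starting material
2 | 2,4,5-trimethoxybenzaldehyde | COc1cc(OC)c(C=O)cc1OC | starting material
3 | (E)-2-methyl-1-(2,4,5-trimethoxyphenyl)pent-1-en-3-one | CCC(=O)/C(C)=C/c1cc(OC)c(OC)cc1OC | intermediate
4 | propanal | CCC=O | starting material
5 | (E)-5-hydroxy-2,4-dimethyl-1-(2,4,5-trimethoxyphenyl)hept-1-en-3-one, racemic, carbinol and α-methyl centres not controlled | CCC(O)C(C)C(=O)/C(C)=C/c1cc(OC)c(OC)cc1OC | intermediate
6 | (E)-4,6-dimethyl-5-oxo-7-(2,4,5-trimethoxyphenyl)hept-6-en-3-yl acetate, latent divinyl ketone | CCC(OC(C)=O)C(C)C(=O)/C(C)=C/c1cc(OC)c(OC)cc1OC | intermediate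
7 | 2,5-dimethoxyphenol | COc1ccc(OC)c(O)c1 | starting material
8 | (6S,7S)-7-(4-hydroxy-2,5-dimethoxyphenyl)-4,6-dimethyl-5-oxo-7-(2,4,5-trimethoxyphenyl)heptan-3-yl acetate, mixture at the two centres that are erased | CCC(OC(C)=O)C(C)C(=O)[C@@H](C)[C@H](c1cc(OC)c(OC)cc1OC)c1cc(OC)c(O)cc1OC | intermediate
9 | (1S,2S,4E)-1-(4-hydroxy-2,5-dimethoxyphenyl)-2,4-dimethyl-1-(2,4,5-trimethoxyphenyl)hept-4-en-3-one | CC/C=C(\C)C(=O)[C@@H](C)[C@H](c1cc(OC)c(OC)cc1OC)c1cc(OC)c(O)cc1OC | intermediate
10 | spiro ketone; ethyl, C2 methyl, C5 aryl and the CH= edge on one face, C4 methyl and the C(OMe)= edge on the other | CC[C@@H]1[C@H](C)C(=O)[C@@H](C)[C@H](c2cc(OC)c(OC)cc2OC)[C@]12C=C(OC)C(=O)C=C2OC | intermediate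
11 | 1-bromo-2,4,5-trimethoxybenzene | COc1cc(OC)c(Br)cc1OC | starting material
12 | (2,4,5-trimethoxyphenyl)lithium | [Li]c1cc(OC)c(OC)cc1OC | intermediate
13 | dichloro(2,4,5-trimethoxyphenyl)cerium | Cl[Ce](Cl)c1cc(OC)c(OC)cc1OC | intermediate
14 | C3 tertiary alcohol, OH on the face of the C2 methyl (expected epimer; both epimers converge in step 6) | CC[C@@H]1[C@H](C)[C@@](O)(c2cc(OC)c(OC)cc2OC)[C@@H](C)[C@H](c2cc(OC)c(OC)cc2OC)[C@]12C=C(OC)C(=O)C=C2OC | intermediate
15 | tatanan B | CC[C@@H]1[C@H](C)[C@H](c2cc(OC)c(OC)cc2OC)[C@@H](C)[C@H](c2cc(OC)c(OC)cc2OC)[C@]12C=C(OC)C(=O)C=C2OC | target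

Total step count: 6. Longest linear sequence: 6 (steps 1–6; 7 and 11 are bought).

Steps most likely to fail

1. Step 4 (bears the new-method label).
- **Risk:** rearomatising retro-Michael cleavage at C1–C6 or C5–C6 may keep the open phenol as the resting state. Slow re-enolisation may also wash out the kinetic C2 configuration.
- **Fallback:** it uses known chemistry, sets out from 9 and comes back at 10. It removes the C3 carbonyl before ring closure and closes the ring irreversibly.
- **Sequence:** The flask is stopped after the elimination (1,8-diazabicyclo[5.4.0]undec-7-ene instead of KOt-Bu, 0 °C) and 9 is isolated. Corey–Bakshi–Shibata reduction gives the 3R allylic alcohol F1; it uses BH3·SMe2 and the enantiomer of tetrahydro-1-methyl-3,3-diphenyl-1H,3H-pyrrolo[1,2-c][1,3,2]oxazaborole that gives the 3R carbinol. TBSOTf and 2,6-lutidine give the bis-silyl ether F2. Hydroboration (BH3·THF, then NaBO3) adds H to C2 and OH to C1 in syn fashion. It proceeds under A(1,3) control and gives the C1 alcohol F3, which fixes C2 stereospecifically. MsCl and Et3N give the mesylate F4. Bu4NF frees the phenolate, which displaces the mesylate with inversion in a 6-exo-tet alkylative para-dearomatisation to give the spiro silyl ether F5. HF·pyridine gives the spiro alcohol F6, and Dess–Martin oxidation under buffered, non-basic conditions returns 10.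

2. Step 5.
- **Risk:** the aryl metal may add to the cyclohexadienone carbonyl instead. Deprotonation at C2 or C4 followed by ring opening is also possible.
- **Fallback:** it sets out from 10 and comes back at 15, and it uses no carbanion. Only the saturated ketone condenses with TsNHNH2 (MeOH, 50 °C), giving the tosylhydrazone F7. Metal-free reductive coupling with 2,4,5-trimethoxyphenylboronic acid (K2CO3, 1,4-dioxane, 110 °C) follows. It runs through the diazoalkane, a 1,2-aryl shift on boron and protodeboronation, and installs aryl and H at C3 directly. The large aryl group is expected to end equatorial, and a C3 epimer would be removed by chromatography.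

3. Step 6.
- **Risk:** proton loss from the long-lived benzylic cation and re-protonation may scramble C2 and C4. The acid may also heterolyse C5–C6 with rearomatisation.
- **Fallback:** it sets out from 14 and comes back at 15 under neutral radical conditions. KN(SiMe3)2 and then methyl chlorooxoacetate (THF, −78 °C) give the tertiary methyl oxalate F8. Bu3SnH and AIBN (toluene, 90 °C) generate the C3 benzylic radical. This radical takes hydrogen on the same open face that the hydride would use.

Further compounds
F1 | step 4 | (1S,2S,3R,4E)-1-(4-hydroxy-2,5-dimethoxyphenyl)-2,4-dimethyl-1-(2,4,5-trimethoxyphenyl)hept-4-en-3-ol | CC/C=C(\C)[C@H](O)[C@@H](C)[C@H](c1cc(OC)c(OC)cc1OC)c1cc(OC)c(O)cc1OC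
F2 | step 4 | bis(tert-butyldimethylsilyl) ether of F1 (phenol O and C3 O) | CC/C=C(\C)[C@H](O[Si](C)(C)C(C)(C)C)[C@@H](C)[C@H](c1cc(OC)c(OC)cc1OC)c1cc(OC)c(O[Si](C)(C)C(C)(C)C)cc1OC
F3 | step 4 | C1 secondary alcohol from syn hydroboration of F2 | CC[C@H](O)[C@H](C)[C@H](O[Si](C)(C)C(C)(C)C)[C@@H](C)[C@H](c1cc(OC)c(OC)cc1OC)c1cc(OC)c(O[Si](C)(C)C(C)(C)C)cc1OC
F4 | step 4 | C1 methanesulfonate of F3 | CC[C@H](OS(C)(=O)=O)[C@H](C)[C@H](O[Si](C)(C)C(C)(C)C)[C@@H](C)[C@H](c1cc(OC)c(OC)cc1OC)c1cc(OC)c(O[Si](C)(C)C(C)(C)C)cc1OC
F5 | step 4 | spirodienone with equatorial C3 tert-butyldimethylsilyloxy group | CC[C@@H]1[C@H](C)[C@H](O[Si](C)(C)C(C)(C)C)[C@@H](C)[C@H](c2cc(OC)c(OC)cc2OC)[C@]12C=C(OC)C(=O)C=C2OC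
F6 | step 4 | spirodienone C3 alcohol | CC[C@@H]1[C@H](C)[C@H](O)[C@@H](C)[C@H](c2cc(OC)c(OC)cc2OC)[C@]12C=C(OC)C(=O)C=C2OC
F7 | step 5 | C3 N-tosylhydrazone of 10 | CC[C@@H]1[C@H](C)C(=NNS(=O)(=O)c2ccc(C)cc2)[C@@H](C)[C@H](c2cc(OC)c(OC)cc2OC)[C@]12C=C(OC)C(=O)C=C2OC
F8 | step 6 | C3 methyl oxalate of 14 | CC[C@@H]1[C@H](C)[C@@](OC(=O)C(=O)OC)(c2cc(OC)c(OC)cc2OC)[C@@H](C)[C@H](c2cc(OC)c(OC)cc2OC)[C@]12C=C(OC)C(=O)C=C2OC
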